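## Retrosynthetic overview

- Ring B is unmasked last. The C4' hydroxyl comes from a methoxy group by addition–elimination, and the C2'/C5' carbonyls come from a 2,4,5-trimethoxy-3-prenylphenyl group by Ce(IV) oxidation. This leads back to a (3R)-isoflavan.
- The C2 methylene comes from a lactone carbonyl (lactol, then silane), so the O1–C2 bond stays intact once it is made.
- Feature used: in ring C the edge O1–C8a–C4a–C4 is the o-quinone methide of 3,5-dimethoxy-4-prenylphenol, whose two ortho carbons are equivalent (axis through C–OH and C–prenyl). C2–C3 with ring B is an arylacetic acid, so cutting C3–C4 and O1–C2 leaves C3 as the only stereocentre, set on a catalyst-bound enolate.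
- Rings A and B are bought as arenes, and each prenyl group is placed between two methoxy groups by directed lithiation. Ring C is the only ring formed, in one step, and ring B is oxidised afterwards.

Key step: step 9

Conventions: isoflavan numbering (ring C: O1, C2, C3, C4, C4a, C8a; primes for ring B); prenyl = 3-methylbut-2-en-1-yl; tosyl = 4-methylphenylsulfonyl.

Assumption: the usual shielding model for (2S,3R)-HyperBTM (CC(C)[C@@H]1CN2c3ccccc3SC2=N[C@@H]1c1ccccc1), with bond formation anti to the C2 phenyl group, is taken to hold and leads to 3R; if the sense proves opposite, the (2R,3S) catalyst is used with no other change.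

## Route

Step 1
Reactants: 1 3,5-dimethoxyphenol
Product: 2 (3,5-dimethoxyphenoxy)triisopropylsilane
Conditions: TIPSCl, imidazole, DMF, rt
Reagents that add atoms: chlorotriisopropylsilane, CC(C)[Si](Cl)(C(C)C)C(C)C
Why: Imidazole-promoted O-silylation masks the acidic OH with a group that resists n-BuLi and is too bulky and too weakly coordinating to steer metalation to its own ortho positions.

Step 2
Reactants: 2 (3,5-dimethoxyphenoxy)triisopropylsilane; 3 prenyl bromide
Product: 5 (3,5-dimethoxy-4-prenylphenoxy)triisopropylsilane, via aryllithium 4 (not isolated)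
Conditions: n-BuLi, THF, 0 °C → rt; then 3, −78 °C → rt
Reagents that add atoms: none
Why: Directed ortho-metalation removes the C–H flanked by two coordinating methoxy groups, and the aryllithium then displaces bromide at the primary allylic carbon (SN2) to give the linear prenyl group.

Step 3
Reactants: 5 (3,5-dimethoxy-4-prenylphenoxy)triisopropylsilane
Product: 6 3,5-dimethoxy-4-prenylphenol
Conditions: TBAF, THF, 0 °C
Reagents that add atoms: none
Why: Fluoride-driven Si–O cleavage frees the phenol under conditions that leave the aryl methyl ethers and the trisubstituted alkene alone.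

Step 4
Reactants: 6 3,5-dimethoxy-4-prenylphenol; 7 sodium p-toluenesulfinate
Product: 9 3,5-dimethoxy-4-prenyl-2-(tosylmethyl)phenol, via hydroxymethylphenol 8 (not isolated)
Conditions: 37% aq. HCHO (1 equiv), 7 (3 equiv), HCO2H–H2O, rt
Reagents that add atoms: formaldehyde, C=O
Why: In this Mannich-type three-component sulfonylmethylation the phenol is hydroxymethylated ortho to OH, the benzylic alcohol ionises readily and excess soft sulfinate captures it at sulfur; the para position is blocked and the two ortho carbons are equivalent, so only one regioisomer is possible.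

Step 5
Reactants: 10 1,2,4-trimethoxybenzene; 3 prenyl bromide
Product: 12 1,2,4-trimethoxy-3-prenylbenzene, via aryllithium 11 (not isolated)
Conditions: n-BuLi, THF, 0 °C → rt; then 3, −78 °C → rt
Reagents that add atoms: none
Why: Directed ortho-metalation takes C3–H, the only hydrogen lying between two methoxy groups, and SN2 allylation fixes the prenyl group between the future O2' and O4'.

Step 6
Reactants: 12 1,2,4-trimethoxy-3-prenylbenzene
Product: 14 2,4,5-trimethoxy-3-prenylbenzaldehyde, via aryl iminium chloride 13 (not isolated)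
Conditions: POCl3, DMF, 0 → 40 °C; then aq. NaOAc, 0 °C → rt
Reagents that add atoms: N,N-dimethylformamide, CN(C)C=O; water, O
Why: Vilsmeier–Haack formylation goes to C5, which is ortho to one methoxy group and para to another, whereas C6 is activated by a single methoxy group; the isolated trisubstituted alkene is too weak a nucleophile for the chloroiminium ion at this temperature.

Step 7
Reactants: 14 2,4,5-trimethoxy-3-prenylbenzaldehyde
Product: 16 (2,4,5-trimethoxy-3-prenylphenyl)acetonitrile, via tosylvinyl formamide 15 (not isolated)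
Conditions: TosMIC, t-BuOK, DME, −40 °C; then MeOH, reflux
Reagents that add atoms: p-toluenesulfonylmethyl isocyanide, Cc1ccc(cc1)S(=O)(=O)C[N+]#[C-]
Why: In the van Leusen reductive cyanation the TosMIC anion adds to the aldehyde, the oxazoline opens to the vinyl formamide, and methanolysis with loss of sulfinate leaves the one-carbon-homologated nitrile under purely basic conditions that the prenyl group tolerates.

Step 8
Reactants: 16 (2,4,5-trimethoxy-3-prenylphenyl)acetonitrile
Product: 17 (2,4,5-trimethoxy-3-prenylphenyl)acetic acid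
Conditions: KOH, EtOH–H2O, reflux; then cold 1 M HCl to pH 3
Reagents that add atoms: potassium hydroxide, [K+].[OH-]; water, O
Why: Alkaline nitrile hydrolysis gives the carboxylate; the di-ortho-substituted prenylarene gains little from conjugation, so the alkene should not migrate at this temperature, and a brief cold acidification spares it.

Step 9
Reactants: 9 3,5-dimethoxy-4-prenyl-2-(tosylmethyl)phenol; 17 (2,4,5-trimethoxy-3-prenylphenyl)acetic acid
Product: 21 (3R)-5,7-dimethoxy-6-prenyl-3-(2,4,5-trimethoxy-3-prenylphenyl)chroman-2-one, via mixed pivalic anhydride 18 (not isolated), via o-quinone methide 19 (not isolated), via C1-ammonium enolate 20 (not isolated)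
Conditions: 17 (1.5 equiv), t-BuCOCl, iPr2NEt, CH2Cl2, 0 °C; then (2S,3R)-HyperBTM (10 mol %), 9 and iPr2NEt added slowly, −20 °C
Reagents that add atoms: none
Why: Pivaloyl chloride turns 17 into anhydride 18, which acylates the isothiourea nitrogen, and deprotonation gives the (Z)-enolate 20, kept coplanar with the catalyst by a 1,5 O···S contact, while iPr2NEt ionises the phenol of 9 so that toluenesulfinate departs and methide 19 appears at low concentration. C3 of 20 adds to the methylene carbon C4 of 19 (C3–C4 bond), ring A regains aromaticity, and the freed phenoxide O1 attacks the acyl ammonium carbon C2 (O1–C2 bond) in a 6-exo-trig acyl transfer that closes ring C and releases the catalyst. The closest known reaction type is the isothiourea-catalysed Michael addition–lactonisation of arylacetic acids, including its [4+2] form on o-quinone methides released in situ from 2-(sulfonylalkyl)phenols. C3 is the only new stereocentre and the catalyst sets it: the pseudoaxial C2 phenyl group of (2S,3R)-HyperBTM covers the Si face of the enolate carbon, so C4 is bonded on the Re face, which corresponds to 3R. Site selectivity is secured by the substrate, because the equivalent ortho carbons of phenol 6 allow only one methide and its methylene carbon is the only soft electrophilic site. The selectivity still to be protected is the configuration at the acidic C3–H of aryl ester 21, hence a hindered amine as the only base, sub-ambient temperature and direct use in step 10.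

Step 10
Reactants: 21 (3R)-5,7-dimethoxy-6-prenyl-3-(2,4,5-trimethoxy-3-prenylphenyl)chroman-2-one
Product: 22 (3R)-5,7-dimethoxy-6-prenyl-3-(2,4,5-trimethoxy-3-prenylphenyl)chroman-2-ol (mixture of C2 epimers)
Conditions: DIBAL-H (1.1 equiv), CH2Cl2, −78 °C; MeOH, then aq. Rochelle salt
Reagents that add atoms: none
Why: In this partial reduction of a dihydrocoumarin one hydride adds to C2 and the aluminium hemiacetal persists at −78 °C until the quench; the new C2 centre is irrelevant because it is removed next, and the cold base-free medium leaves C3 untouched.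

Step 11
Reactants: 22 (3R)-5,7-dimethoxy-6-prenyl-3-(2,4,5-trimethoxy-3-prenylphenyl)chroman-2-ol
Product: 23 (3R)-5,7-dimethoxy-6-prenyl-3-(2,4,5-trimethoxy-3-prenylphenyl)chroman
Conditions: Et3SiH (5 equiv), BF3·OEt2 (2 equiv), CH2Cl2, −78 → −40 °C (crude 22 used at once)
Reagents that add atoms: none
Why: In this ionic silane reduction of a lactol BF3 ionises the C2–OH bond and excess silane delivers hydride to C2 of the cyclic oxocarbenium ion, so O1–C2 is kept; without a strong Brønsted acid at this temperature the prenyl alkenes should not be protonated.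

Step 12
Reactants: 23 (3R)-5,7-dimethoxy-6-prenyl-3-(2,4,5-trimethoxy-3-prenylphenyl)chroman
Product: 24 5-[(3R)-5,7-dimethoxy-6-prenylchroman-3-yl]-2-methoxy-3-prenylcyclohexa-2,5-diene-1,4-dione
Conditions: (NH4)2Ce(NO3)6 (2.2 equiv), MeCN–H2O, 0 °C
Reagents that add atoms: water, O
Why: Ce(IV) oxidative demethylation acts on the para-related C2'/C5' methoxy pair, since the 1,2,4-trioxygenated ring B is the easiest to oxidise and the only ring that can lose two methanol molecules to a p-quinone; the 1,3,5-patterned ring A and the alkenes react more slowly, and the mildly acidic medium does not affect C3.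

Step 13
Reactants: 24 5-[(3R)-5,7-dimethoxy-6-prenylchroman-3-yl]-2-methoxy-3-prenylcyclohexa-2,5-diene-1,4-dione
Product: 25 5-[(3R)-5,7-dimethoxy-6-prenylchroman-3-yl]-2-hydroxy-3-prenylcyclohexa-2,5-diene-1,4-dione (target)
Conditions: 0.5 M aq. NaOH (3 equiv), THF, 0 °C, Ar; then cold 1 M HCl to pH 3
Reagents that add atoms: sodium hydroxide, [Na+].[OH-]
Why: In this saponification of a vinylogous ester hydroxide adds at C4' and expels methoxide, C6'–H is β only to the carbonyl that the methoxy group deactivates, the product is ionised at once to its unreactive anion, and the C3–H bond, held near the quinone plane by allylic strain, is poorly aligned for deprotonation, so the configuration should be kept.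

## Compound list

1 | 3,5-dimethoxyphenol | COc1cc(O)cc(OC)c1 | starting material
2 | (3,5-dimethoxyphenoxy)triisopropylsilane | COc1cc(O[Si](C(C)C)(C(C)C)C(C)C)cc(OC)c1 | intermediate
3 | prenyl bromide (1-bromo-3-methylbut-2-ene) | CC(C)=CCBr | starting material
4 | [2,6-dimethoxy-4-(triisopropylsilyloxy)phenyl]lithium | [Li]c1c(OC)cc(O[Si](C(C)C)(C(C)C)C(C)C)cc1OC | intermediate
5 | (3,5-dimethoxy-4-prenylphenoxy)triisopropylsilane | COc1cc(O[Si](C(C)C)(C(C)C)C(C)C)cc(OC)c1CC=C(C)C | intermediate
6 | 3,5-dimethoxy-4-prenylphenol | COc1cc(O)cc(OC)c1CC=C(C)C | intermediate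
7 | sodium p-toluenesulfinate | Cc1ccc(cc1)S(=O)[O-].[Na+] | starting material
8 | 2-(hydroxymethyl)-3,5-dimethoxy-4-prenylphenol | OCc1c(O)cc(OC)c(CC=C(C)C)c1OC | intermediate
9 | 3,5-dimethoxy-4-prenyl-2-(tosylmethyl)phenol | Cc1ccc(cc1)S(=O)(=O)Cc1c(O)cc(OC)c(CC=C(C)C)c1OC | intermediate
10 | 1,2,4-trimethoxybenzene | COc1ccc(OC)c(OC)c1 | starting material
11 | (2,3,6-trimethoxyphenyl)lithium | [Li]c1c(OC)ccc(OC)c1OC | intermediate
12 | 1,2,4-trimethoxy-3-prenylbenzene | COc1ccc(OC)c(CC=C(C)C)c1OC | intermediate
13 | N,N-dimethyl-(2,4,5-trimethoxy-3-prenylbenzylidene)iminium chloride | C[N+](C)=Cc1cc(OC)c(OC)c(CC=C(C)C)c1OC.[Cl-] | intermediate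
14 | 2,4,5-trimethoxy-3-prenylbenzaldehyde | COc1cc(C=O)c(OC)c(CC=C(C)C)c1OC | intermediate
15 | N-[2-(2,4,5-trimethoxy-3-prenylphenyl)-1-tosylethenyl]formamide | O=CNC(=Cc1cc(OC)c(OC)c(CC=C(C)C)c1OC)S(=O)(=O)c1ccc(C)cc1 | intermediate
16 | (2,4,5-trimethoxy-3-prenylphenyl)acetonitrile | N#CCc1cc(OC)c(OC)c(CC=C(C)C)c1OC | intermediate
17 | (2,4,5-trimethoxy-3-prenylphenyl)acetic acid | OC(=O)Cc1cc(OC)c(OC)c(CC=C(C)C)c1OC | intermediate
18 | pivalic (2,4,5-trimethoxy-3-prenylphenyl)acetic anhydride | CC(C)(C)C(=O)OC(=O)Cc1cc(OC)c(OC)c(CC=C(C)C)c1OC | intermediate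
19 | 3,5-dimethoxy-6-methylidene-4-prenylcyclohexa-2,4-dien-1-one | C=C1C(=O)C=C(OC)C(CC=C(C)C)=C1OC | intermediate
20 | (Z)-C1-ammonium enolate of 17 bound to N1 of (2S,3R)-HyperBTM (zwitterion) | COc1cc(/C=C(\[O-])[N+]2=C3Sc4ccccc4N3C[C@@H](C(C)C)[C@H]2c5ccccc5)c(OC)c(CC=C(C)C)c1OC | intermediate
21 | (3R)-5,7-dimethoxy-6-prenyl-3-(2,4,5-trimethoxy-3-prenylphenyl)chroman-2-one | COc1cc2c(c(OC)c1CC=C(C)C)C[C@H](c1cc(OC)c(OC)c(CC=C(C)C)c1OC)C(=O)O2 | intermediate
22 | (3R)-5,7-dimethoxy-6-prenyl-3-(2,4,5-trimethoxy-3-prenylphenyl)chroman-2-ol, C2 epimers | COc1cc2c(c(OC)c1CC=C(C)C)C[C@H](c1cc(OC)c(OC)c(CC=C(C)C)c1OC)C(O)O2 | intermediate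
23 | (3R)-5,7-dimethoxy-6-prenyl-3-(2,4,5-trimethoxy-3-prenylphenyl)chroman | COc1cc2c(c(OC)c1CC=C(C)C)C[C@H](c1cc(OC)c(OC)c(CC=C(C)C)c1OC)CO2 | intermediate
24 | 5-[(3R)-5,7-dimethoxy-6-prenylchroman-3-yl]-2-methoxy-3-prenylcyclohexa-2,5-diene-1,4-dione | COc1cc2c(c(OC)c1CC=C(C)C)C[C@H](C1=CC(=O)C(OC)=C(CC=C(C)C)C1=O)CO2 | intermediate
25 | 5-[(3R)-5,7-dimethoxy-6-prenylchroman-3-yl]-2-hydroxy-3-prenylcyclohexa-2,5-diene-1,4-dione (CNP0241224.1) | COc1cc2c(c(OC)c1CC=C(C)C)C[C@H](C1=CC(=O)C(O)=C(CC=C(C)C)C1=O)CO2 | target

## Step count and risks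

Total step count: 13.
Longest linear sequence: 9 steps (steps 1–4 or steps 5–8, then steps 9–13).

**1. Step 9.**
- What may go wrong:
  - The unsubstituted methide may self-condense faster than the enolate captures it.
  - The phenol oxygen of 9 may be acylated before sulfinate has left.
  - An ortho-substituted aryl group on the enolate may weaken shielding of one face.
  - Base may erode the configuration at C3 after ring closure.
- Fallback (auxiliary control instead of catalyst control; sets out from 17 and 9, returns at 21):
  - Acid 17 is activated as anhydride 18 and coupled with lithiated (R)-4-benzyloxazolidin-2-one to give the N-acyl oxazolidinone F1.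
  - The chelated (Z)-sodium enolate of F1 (NaHMDS, THF, −78 °C) is treated with the preformed sodium phenoxide of 9.
  - On warming to about −40 °C the methide is released and is attacked on the enolate face away from the benzyl group. A cold acetic acid quench then gives the phenol imide F2.
  - LiOH/H2O2 (THF–H2O, 0 °C) removes the auxiliary to give the hydroxy acid F3.
  - EDC·HCl in CH2Cl2 at 0 °C closes the lactone to 21.

**2. Step 11.**
- What may go wrong:
  - Proton loss from C3 of the oxocarbenium ion may compete with hydride delivery, and reprotonation would then erode the configuration.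
  - The lactol may open to the enolisable α-aryl aldehyde before ionisation.
  - The Lewis acid may attack the prenyl alkenes.
- Fallback (ring opening and SN2 re-closure instead of deoxygenation; sets out from 21, returns at 23):
  - LiBH4 in THF at 0 °C reduces the lactone fully to the phenol alcohol F4.
  - A Mitsunobu reaction (PPh3, DIAD, THF, 0 °C) re-forms O1–C2 by displacement at the primary carbon. No cationic or enolisable species at C2 is involved and C3 is not touched. The cost is that the O1–C2 bond made in step 9 is broken and made again.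

**3. Step 4.**
- What may go wrong:
  - A second molecule of the very electron-rich phenol may capture the benzylic electrophile instead of sulfinate (methylene bridging).
  - A second substitution may occur at the other ortho carbon.
  - Acid may promote reversal of sulfone formation.
- Fallback (amine-trapped Mannich route under non-acidic conditions; sets out from 6, returns at 9):
  - Aqueous dimethylamine and formaldehyde (1 equiv each, EtOH, 0 °C → rt) give the Mannich base F5, which does not ionise under the basic conditions.
  - Methyl iodide in MeCN quaternises the nitrogen to give the ammonium iodide F6.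
  - Salt 7 in MeCN–H2O at rt–40 °C replaces trimethylamine by sulfinate to give 9.

## Further compounds

F1 | step 9 | (4R)-4-benzyl-3-[(2,4,5-trimethoxy-3-prenylphenyl)acetyl]oxazolidin-2-one | O=C1OC[C@@H](Cc2ccccc2)N1C(=O)Cc1cc(OC)c(OC)c(CC=C(C)C)c1OC
F2 | step 9 | (4R)-4-benzyl-3-[(2R)-3-(6-hydroxy-2,4-dimethoxy-3-prenylphenyl)-2-(2,4,5-trimethoxy-3-prenylphenyl)propanoyl]oxazolidin-2-one | O=C1OC[C@@H](Cc2ccccc2)N1C(=O)[C@H](Cc1c(O)cc(OC)c(CC=C(C)C)c1OC)c1cc(OC)c(OC)c(CC=C(C)C)c1OC
F3 | step 9 | (2R)-3-(6-hydroxy-2,4-dimethoxy-3-prenylphenyl)-2-(2,4,5-trimethoxy-3-prenylphenyl)propanoic acid | OC(=O)[C@H](Cc1c(O)cc(OC)c(CC=C(C)C)c1OC)c1cc(OC)c(OC)c(CC=C(C)C)c1OC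
F4 | step 11 | 2-[(2R)-3-hydroxy-2-(2,4,5-trimethoxy-3-prenylphenyl)propyl]-3,5-dimethoxy-4-prenylphenol | OC[C@H](Cc1c(O)cc(OC)c(CC=C(C)C)c1OC)c1cc(OC)c(OC)c(CC=C(C)C)c1OC
F5 | step 4 | 2-[(dimethylamino)methyl]-3,5-dimethoxy-4-prenylphenol | CN(C)Cc1c(O)cc(OC)c(CC=C(C)C)c1OC
F6 | step 4 | (2-hydroxy-4,6-dimethoxy-5-prenylbenzyl)trimethylammonium iodide | C[N+](C)(C)Cc1c(O)cc(OC)c(CC=C(C)C)c1OC.[I-]
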